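**Retrosynthetic overview**

- The strategy rests on the benzo ring (ring A) of the chromen-4-one: C6 and C8 are its only two carbons without oxygen in a 5,7-dihydroxy precursor, each sits ortho/para to the phenolic C5–OH and C7–OH, and both carry OMe in the target, so both C–OMe bonds are cut back to C–Br and then to C–H.
- Target 11 ⇒ benzyl-protected 10 (O-debenzylation on ring B) ⇒ 6,8-dibromide 8 (twofold Cu-mediated aryl C–OMe formation) ⇒ 5,7-dihydroxyflavone 7 (twofold bromination).
- 7 ⇒ 1,3-diketone 6 (C8a–O1–C2 closure by cyclodehydration) ⇒ phloroacetophenone 5 + aroyl chloride 4 (C-aroylation of the methyl ketone).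
- 4 ⇐ methyl 3-O-methylgallate 1 by dibenzylation, saponification and chlorination.
- Ring order: rings A and B are purchased; the pyranone ring C is the only ring formed (step 5); no stereocentre is present.

Key step: step 7

Remark: the target is an achiral flavone without any stereocentre, so no stereocontrol is required; phloroacetophenone is assumed to be used anhydrous (dried monohydrate).

**Route**

Step 1
Reactants: 1 methyl 3,4-dihydroxy-5-methoxybenzoate
Product: 2 methyl 3,4-bis(benzyloxy)-5-methoxybenzoate
Conditions: BnBr (2.4 equiv), K2CO3 (3 equiv), DMF, 60 °C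
Reagents that add atoms: benzyl bromide, BrCc1ccccc1
Why: Williamson ether synthesis in which both catechol phenoxides are alkylated by benzyl bromide under carbonate conditions that leave the methyl ester and the methyl ether untouched.

Step 2
Reactants: 2 methyl 3,4-bis(benzyloxy)-5-methoxybenzoate
Product: 3 3,4-bis(benzyloxy)-5-methoxybenzoic acid
Conditions: NaOH (aq), THF–MeOH, 60 °C; then 1 M HCl
Reagents that add atoms: sodium hydroxide, [Na+].[OH-]
Why: Ester saponification (acyl–oxygen cleavage) of an unhindered methyl benzoate; benzyl and methyl aryl ethers are stable to aqueous hydroxide.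

Step 3
Reactants: 3 3,4-bis(benzyloxy)-5-methoxybenzoic acid
Product: 4 3,4-bis(benzyloxy)-5-methoxybenzoyl chloride
Conditions: (COCl)2 (1.5 equiv), cat. DMF, CH2Cl2, 0 °C → rt; evaporate, use crude
Reagents that add atoms: oxalyl chloride, O=C(Cl)C(=O)Cl
Why: Vilsmeier-type activation by oxalyl chloride/DMF turns the acid into the acid chloride at low temperature with only gaseous by-products, so the crude chloride should be usable directly.

Step 4
Reactants: 5 1-(2,4,6-trihydroxyphenyl)ethanone; 4 3,4-bis(benzyloxy)-5-methoxybenzoyl chloride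
Product: 6 1-[3,4-bis(benzyloxy)-5-methoxyphenyl]-3-(2,4,6-trihydroxyphenyl)propane-1,3-dione (largely enolised)
Conditions: 5, LiHMDS (5 equiv), THF, −78 → −10 °C; then 4 (1.0 equiv), −78 °C → rt; aq. HCl quench
Reagents that add atoms: none
Why: Claisen-type C-aroylation of the lithium polyanion of 5 (three phenoxides plus the ketone enolate), the one-flask counterpart of the Baker–Venkataraman aroylation/acyl shift: the enolate carbon is the most nucleophilic site, any ortho O-aroyl ester is carried to the same diketone by base-induced O→C acyl transfer, and the fifth equivalent of base absorbs the acidic diketone proton.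

Step 5
Reactants: 6 1-[3,4-bis(benzyloxy)-5-methoxyphenyl]-3-(2,4,6-trihydroxyphenyl)propane-1,3-dione
Product: 7 2-[3,4-bis(benzyloxy)-5-methoxyphenyl]-5,7-dihydroxychromen-4-one
Conditions: NaOAc, AcOH, 110 °C
Reagents that add atoms: none
Why: Cyclodehydration of an o-hydroxyaryl 1,3-diketone (last stage of the Baker–Venkataraman flavone synthesis): an ortho phenol adds to the enolised aryl-ketone carbon and the hemiketal loses water to close the pyranone, the two ortho hydroxyls being equivalent, while the buffered medium without mineral acid spares the benzyl ethers.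

Step 6
Reactants: 7 2-[3,4-bis(benzyloxy)-5-methoxyphenyl]-5,7-dihydroxychromen-4-one
Product: 8 2-[3,4-bis(benzyloxy)-5-methoxyphenyl]-6,8-dibromo-5,7-dihydroxychromen-4-one
Conditions: NBS (2.05 equiv), DMF, 0 °C → rt, dark
Reagents that add atoms: N-bromosuccinimide, O=C1CCC(=O)N1Br
Why: Electrophilic aromatic bromination: C6 and C8 are the only free positions of ring A and each lies ortho/para to the two free phenols, so they should react far faster than C3 or the non-phenolic ring-B carbons, which are deactivated by conjugation with the pyranone.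

Step 7
Reactants: 8 2-[3,4-bis(benzyloxy)-5-methoxyphenyl]-6,8-dibromo-5,7-dihydroxychromen-4-one; 9 sodium methoxide
Product: 10 2-[3,4-bis(benzyloxy)-5-methoxyphenyl]-5,7-dihydroxy-6,8-dimethoxychromen-4-one
Conditions: NaOMe (30% in MeOH, ca. 12 equiv), CuBr (1 equiv), DMF, 115 °C, Ar, degassed; then aq. HCl, EDTA wash
Reagents that add atoms: sodium methoxide (compound 9), C[O-].[Na+]
Why: CuBr and excess NaOMe form copper(I) methoxide/cuprate species that insert into each C–Br bond of the bis-phenoxide of 8 (oxidative addition or its σ-bond-metathesis equivalent) and release the aryl methyl ether by reductive elimination, so the C6–OMe and C8–OMe bonds are made in one operation. The closest known reaction type is the Ullmann-type copper-mediated methoxylation of aryl bromides, which is established for 6- and 8-bromo-5,7-dihydroxyflavones in DMF–methanol. No ring is closed and no stereocentre is created. The step needs complete twofold substitution to outrun reductive debromination, which a large excess of concentrated methoxide, a full equivalent of Cu(I), exclusion of air and water and a temperature near 115 °C should favour. Positional selectivity is already fixed by the two C–Br bonds, the ring-B benzyl and methyl ethers carry no halogen and are inert to methoxide, and because C6 and C8 end up identically substituted any reversible methoxide-induced opening and reclosure of the pyranone (Wessely–Moser pathway) returns the same flavone.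

Step 8
Reactants: 10 2-[3,4-bis(benzyloxy)-5-methoxyphenyl]-5,7-dihydroxy-6,8-dimethoxychromen-4-one
Product: 11 2-(3,4-dihydroxy-5-methoxyphenyl)-5,7-dihydroxy-6,8-dimethoxychromen-4-one (5,7,3',4'-tetrahydroxy-6,8,5'-trimethoxyflavone)
Conditions: H2 (1 atm), 10% Pd/C, THF–MeOH, rt
Reagents that add atoms: none
Why: Catalytic hydrogenolysis of aryl benzyl ethers over Pd/C at ambient pressure; the aryl methyl ethers and the conjugated C2=C3 bond of the flavone should not be reduced under these mild conditions.

**Compound list**

1 | methyl 3,4-dihydroxy-5-methoxybenzoate | COC(=O)c1cc(O)c(O)c(OC)c1 | starting material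
2 | methyl 3,4-bis(benzyloxy)-5-methoxybenzoate | COC(=O)c1cc(OC)c(OCc2ccccc2)c(OCc2ccccc2)c1 | intermediate
3 | 3,4-bis(benzyloxy)-5-methoxybenzoic acid | OC(=O)c1cc(OC)c(OCc2ccccc2)c(OCc2ccccc2)c1 | intermediate
4 | 3,4-bis(benzyloxy)-5-methoxybenzoyl chloride | ClC(=O)c1cc(OC)c(OCc2ccccc2)c(OCc2ccccc2)c1 | intermediate
5 | 1-(2,4,6-trihydroxyphenyl)ethanone | CC(=O)c1c(O)cc(O)cc1O | starting material
6 | 1-[3,4-bis(benzyloxy)-5-methoxyphenyl]-3-(2,4,6-trihydroxyphenyl)propane-1,3-dione | O=C(CC(=O)c1c(O)cc(O)cc1O)c1cc(OC)c(OCc2ccccc2)c(OCc2ccccc2)c1 | intermediate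
7 | 2-[3,4-bis(benzyloxy)-5-methoxyphenyl]-5,7-dihydroxychromen-4-one | COc1cc(-c2cc(=O)c3c(O)cc(O)cc3o2)cc(OCc2ccccc2)c1OCc1ccccc1 | intermediate
8 | 2-[3,4-bis(benzyloxy)-5-methoxyphenyl]-6,8-dibromo-5,7-dihydroxychromen-4-one | COc1cc(-c2cc(=O)c3c(O)c(Br)c(O)c(Br)c3o2)cc(OCc2ccccc2)c1OCc1ccccc1 | intermediate
9 | sodium methoxide | C[O-].[Na+] | starting material
10 | 2-[3,4-bis(benzyloxy)-5-methoxyphenyl]-5,7-dihydroxy-6,8-dimethoxychromen-4-one | COc1cc(-c2cc(=O)c3c(O)c(OC)c(O)c(OC)c3o2)cc(OCc2ccccc2)c1OCc1ccccc1 | intermediate
11 | 2-(3,4-dihydroxy-5-methoxyphenyl)-5,7-dihydroxy-6,8-dimethoxychromen-4-one | COc1cc(-c2cc(=O)c3c(O)c(OC)c(O)c(OC)c3o2)cc(O)c1O | target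

**Step count and risks**

Total step count: 8. Longest linear sequence: 8 steps (1 → 2 → 3 → 4 → 6 → 7 → 8 → 10 → 11); phloroacetophenone 5 enters at step 4.

Steps most likely to fail:

1. Step 7. The electron-rich bis-phenoxide may react sluggishly, so that substitution stops at a mono-ether, bromine is lost reductively, or the polyphenoxide is degraded oxidatively at high temperature. Fallback: copper chemistry on the free phenoxide is replaced by palladium-catalysed C–O coupling on a protected substrate. Setting out from 8, both phenols are benzylated (BnBr, K2CO3, DMF, 70 °C) to give 5,7-bis(benzyloxy)-2-[3,4-bis(benzyloxy)-5-methoxyphenyl]-6,8-dibromochromen-4-one F1. This neutral dibromide is coupled with methanol under Buchwald-type etherification conditions (tBuBrettPhos Pd G3, Cs2CO3, MeOH, toluene, 70 °C) to give 5,7-bis(benzyloxy)-2-[3,4-bis(benzyloxy)-5-methoxyphenyl]-6,8-dimethoxychromen-4-one F2. Hydrogenolysis of all four benzyl ethers under the conditions of step 8 then comes back to the route at the target 11.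

2. Step 4. The polyanion may be poorly soluble, and competing O-aroylation or multiple acylation may divert the acid chloride, so that conversion to the C-aroylated diketone is low. Fallback: the classical carbonate-mediated one-pot Baker–Venkataraman sequence with excess acid chloride. Setting out from 5 and 4 (3.3 equiv) with K2CO3 in refluxing acetone, O-aroylation, acyl shift, second C-aroylation and ring closure should give 2-[3,4-bis(benzyloxy)-5-methoxyphenyl]-3-[3,4-bis(benzyloxy)-5-methoxybenzoyl]-5-hydroxy-4-oxochromen-7-yl 3,4-bis(benzyloxy)-5-methoxybenzoate F3. Heating F3 with 5% KOH in aqueous ethanol, followed by acidification, cleaves the 7-ester and removes the 3-aroyl group by ring opening, retro-Claisen cleavage and reclosure. This comes back to the route at flavone 7 and bypasses 6; the two equivalents of acid 3 released are recycled.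

3. Step 6. Bromination may run past the dibromide onto C3 or the alkoxy-rich ring B, or stop at a monobromide. Fallback: the halogens are installed before the flavone is built, when no competing aryl ring is present. Setting out from 5, NBS (2 equiv, MeCN, 0 °C) should give 1-(3,5-dibromo-2,4,6-trihydroxyphenyl)ethanone F4. Aroylation of its lithium polyanion with 4 under the conditions of step 4 gives 1-[3,4-bis(benzyloxy)-5-methoxyphenyl]-3-(3,5-dibromo-2,4,6-trihydroxyphenyl)propane-1,3-dione F5. Cyclodehydration under the conditions of step 5 comes back to the route at dibromide 8.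

**Further compounds**

F1 | step 7 | 5,7-bis(benzyloxy)-2-[3,4-bis(benzyloxy)-5-methoxyphenyl]-6,8-dibromochromen-4-one | COc1cc(-c2cc(=O)c3c(OCc4ccccc4)c(Br)c(OCc4ccccc4)c(Br)c3o2)cc(OCc2ccccc2)c1OCc1ccccc1
F2 | step 7 | 5,7-bis(benzyloxy)-2-[3,4-bis(benzyloxy)-5-methoxyphenyl]-6,8-dimethoxychromen-4-one | COc1cc(-c2cc(=O)c3c(OCc4ccccc4)c(OC)c(OCc4ccccc4)c(OC)c3o2)cc(OCc2ccccc2)c1OCc1ccccc1
F3 | step 4 | 2-[3,4-bis(benzyloxy)-5-methoxyphenyl]-3-[3,4-bis(benzyloxy)-5-methoxybenzoyl]-5-hydroxy-4-oxochromen-7-yl 3,4-bis(benzyloxy)-5-methoxybenzoate | O=C(Oc1cc(O)c2c(c1)oc(-c1cc(OC)c(OCc3ccccc3)c(OCc3ccccc3)c1)c(C(=O)c1cc(OC)c(OCc3ccccc3)c(OCc3ccccc3)c1)c2=O)c1cc(OC)c(OCc2ccccc2)c(OCc2ccccc2)c1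
F4 | step 6 | 1-(3,5-dibromo-2,4,6-trihydroxyphenyl)ethanone | CC(=O)c1c(O)c(Br)c(O)c(Br)c1O
F5 | step 6 | 1-[3,4-bis(benzyloxy)-5-methoxyphenyl]-3-(3,5-dibromo-2,4,6-trihydroxyphenyl)propane-1,3-dione | O=C(CC(=O)c1c(O)c(Br)c(O)c(Br)c1O)c1cc(OC)c(OCc2ccccc2)c(OCc2ccccc2)c1
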